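**Retrosynthetic overview**
1. Target 15 ⇐ artocarpin 13. The oxepine is closed last: enantioselective epoxidation of the 3-prenyl group gives (S)-epoxide 14, which the 2'-phenoxide opens 7-exo-tet with inversion to set (R), in one pot on the unprotected flavone.
2. 13 ⇐ flavone 6 by C6 iodination/Suzuki alkenylation, C3 lithiation/prenylation and MOM removal.
3. 6 ⇐ chalcone 4 by oxa-Michael closure to flavanone 5 and dehydrogenation ⇐ acetophenone 3 + aldehyde 2 (Claisen–Schmidt).
4. Ring order: A and B rings are bought (3 and 1); pyranone ring in step 3; oxepine ring in step 8.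

Assumption: flavone numbering is used (B ring primed); the stereocentre in the SMILES is (R); the L-fructose-derived (ent-)Shi ketone is a purchased catalyst.

**Step 1**
Reactants: 1 2,4-dihydroxybenzaldehyde
Product: 2 2,4-bis(methoxymethoxy)benzaldehyde
Conditions: MOMCl (3 equiv), K2CO3 (4 equiv), acetone, 0 °C → reflux
Reagents that add atoms: chloromethyl methyl ether (MOMCl) COCCl
Why: Williamson-type O-alkylation of both phenoxides gives base-stable MOM ethers, so the aldehyde stays electrophilic in the aldol step.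

**Step 2**
Reactants: 3 1-(2,6-dihydroxy-4-methoxyphenyl)ethan-1-one; 2 2,4-bis(methoxymethoxy)benzaldehyde
Product: 4 (E)-3-[2,4-bis(methoxymethoxy)phenyl]-1-(2,6-dihydroxy-4-methoxyphenyl)prop-2-en-1-one (chalcone)
Conditions: KOH (50% aq, 15 equiv), EtOH, 25 °C, 48 h; AcOH to pH 6 at 0 °C
Reagents that add atoms: none
Why: Claisen–Schmidt condensation (aldol addition, then E1cB dehydration to the E-enone) as for other 2',6'-dihydroxy-4'-methoxychalcones; partial closure to the flavanone on work-up is harmless because step 3 passes through that compound.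

**Step 3**
Reactants: 4 chalcone
Product: 6 5-hydroxy-7-methoxy-2-[2,4-bis(methoxymethoxy)phenyl]-4H-chromen-4-one (flavone), via flavanone 5 (not isolated)
Conditions: pyridine, 95 °C, 1 h; then I2 (1.1 equiv), 95 °C, 8 h
Reagents that add atoms: none
Why: 6-endo oxa-Michael closure to the flavanone followed by iodine-mediated dehydrogenation (C3 iodination, then loss of HI) copies the chalcone isomerase/flavone synthase sequence, the basic medium spares the MOM ethers, and the racemic C2 centre of 5 is erased on aromatisation.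

**Step 4**
Reactants: 6 flavone
Product: 7 5-hydroxy-6-iodo-7-methoxy-2-[2,4-bis(methoxymethoxy)phenyl]-4H-chromen-4-one
Conditions: BnMe3N·ICl2 (1.05 equiv), CaCO3 (1.5 equiv), CH2Cl2/MeOH (5:2), 25 °C
Reagents that add atoms: benzyltrimethylammonium dichloroiodate C[N+](C)(C)Cc1ccccc1.Cl[I-]Cl
Why: electrophilic aromatic iodination, which goes to C6 (ortho to the free chelated 5-OH) in 5-hydroxy-7-methoxyflavones, while the B ring carries only ether donors and is deactivated by the chromone.

**Step 5**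
Reactants: 8 3-methylbut-1-yne; 7 6-iodoflavone
Product: 10 5-hydroxy-7-methoxy-6-[(E)-3-methylbut-1-en-1-yl]-2-[2,4-bis(methoxymethoxy)phenyl]-4H-chromen-4-one, via alkenylboronate 9 (not isolated)
Conditions: 8 (1.5 equiv), HBpin (1.2 equiv), Cp2Zr(H)Cl (5 mol%), Et3N (10 mol%), neat, sealed tube, 60 °C; then 7 (1.0 equiv), Pd(dppf)Cl2 (5 mol%), K3PO4, dioxane/H2O, 80 °C
Reagents that add atoms: none
Why: zirconium-catalysed syn-hydroboration gives only the (E)-alkenyl pinacolboronate (the alkyne is in excess, so no HBpin is left), and the Suzuki–Miyaura coupling transfers it to C6 with retention of the E geometry.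

**Step 6**
Reactants: 10 6-alkenylflavone
Product: 12 2',4'-di-O-MOM-artocarpin [5-hydroxy-7-methoxy-6-[(E)-3-methylbut-1-en-1-yl]-3-(3-methylbut-2-en-1-yl)-2-[2,4-bis(methoxymethoxy)phenyl]-4H-chromen-4-one], via dilithio flavone 11 (not isolated)
Conditions: LDA (2.6 equiv), THF, −78 °C, 1 h; CuBr·SMe2 (20 mol%), prenyl bromide (1.5 equiv), −78 → −30 °C; aq. NH4Cl
Reagents that add atoms: prenyl bromide (1-bromo-3-methylbut-2-ene) CC(C)=CCBr
Why: after deprotonation of the 5-OH, LDA removes the C3–H (directed vinylic lithiation of a flavone, assisted by the C4 carbonyl and 2'-OMOM oxygens), and copper-catalysed SN2 allylation of the C3 anion gives the linear prenyl group while the chelated lithium 5-phenoxide stays inert at low temperature.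

**Step 7**
Reactants: 12 2',4'-di-O-MOM-artocarpin
Product: 13 artocarpin [2-(2,4-dihydroxyphenyl)-5-hydroxy-7-methoxy-6-[(E)-3-methylbut-1-en-1-yl]-3-(3-methylbut-2-en-1-yl)-4H-chromen-4-one]
Conditions: 2 M HCl, MeOH/THF (1:1), 40 °C, 3 h
Reagents that add atoms: none
Why: acid-catalysed acetal exchange with methanol cleaves the two aryl MOM ethers (good phenol leaving groups on the chromone-conjugated ring) under conditions mild enough to leave both alkenes untouched.

**Step 8**
Reactants: 13 artocarpin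
Product: 15 target (R)-oxepinoflavone CNP0216454.1, via (S)-epoxide 14 (not isolated)
Conditions: ent-Shi ketone (1,2:4,5-di-O-isopropylidene-β-L-erythro-2,3-hexodiulo-2,6-pyranose, 30 mol%), Oxone (1.4 equiv), K2CO3 (5.8 equiv), Bu4NHSO4 (cat.), MeCN/DMM–aq. Na2B4O7/EDTA buffer (pH ≈ 10.5), −10 → 0 °C, 2 h; then 25–40 °C, 8 h
Reagents that add atoms: potassium peroxymonosulfate (active component of Oxone) [K+].[O-]S(=O)(=O)OO
Why: Proposed new method: the chiral dioxirane from the ent-Shi ketone should epoxidise the isolated trisubstituted 3-prenyl alkene (spiro transition state, faster than the hindered trans-disubstituted styrenyl alkene) to the (S)-epoxide 14, and at pH 10.5 the 2'-phenoxide should open it by 7-exo-tet SN2 attack at the secondary carbon with inversion to set the (R)-centre and the tertiary alcohol, as an epoxidase/ring-closure pair would; the closest known reaction type is Shi epoxidation of O-protected ortho-prenylphenols followed by base-induced exo closure to 2-(2-hydroxypropan-2-yl)dihydrobenzofurans, here run unprotected and in one pot.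

**Compound list**
1 | 2,4-dihydroxybenzaldehyde | O=Cc1ccc(O)cc1O | starting material
2 | 2,4-bis(methoxymethoxy)benzaldehyde | O=Cc1ccc(OCOC)cc1OCOC | intermediate
3 | 1-(2,6-dihydroxy-4-methoxyphenyl)ethan-1-one | CC(=O)c1c(O)cc(OC)cc1O | starting material
4 | (E)-3-[2,4-bis(methoxymethoxy)phenyl]-1-(2,6-dihydroxy-4-methoxyphenyl)prop-2-en-1-one | COc1cc(O)c(C(=O)/C=C/c2ccc(OCOC)cc2OCOC)c(O)c1 | intermediate
5 | (±)-5-hydroxy-7-methoxy-2-[2,4-bis(methoxymethoxy)phenyl]chroman-4-one | COc1cc(O)c2C(=O)CC(c3ccc(OCOC)cc3OCOC)Oc2c1 | intermediate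
6 | 5-hydroxy-7-methoxy-2-[2,4-bis(methoxymethoxy)phenyl]-4H-chromen-4-one | COc1cc2oc(-c3ccc(OCOC)cc3OCOC)cc(=O)c2c(O)c1 | intermediate
7 | 5-hydroxy-6-iodo-7-methoxy-2-[2,4-bis(methoxymethoxy)phenyl]-4H-chromen-4-one | COc1cc2oc(-c3ccc(OCOC)cc3OCOC)cc(=O)c2c(O)c1I | intermediate
8 | 3-methylbut-1-yne | CC(C)C#C | starting material
9 | (E)-4,4,5,5-tetramethyl-2-(3-methylbut-1-en-1-yl)-1,3,2-dioxaborolane | CC(C)/C=C/B1OC(C)(C)C(C)(C)O1 | intermediate
10 | 5-hydroxy-7-methoxy-6-[(E)-3-methylbut-1-en-1-yl]-2-[2,4-bis(methoxymethoxy)phenyl]-4H-chromen-4-one | COc1cc2oc(-c3ccc(OCOC)cc3OCOC)cc(=O)c2c(O)c1/C=C/C(C)C | intermediate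
11 | C3-lithio lithium 5-phenoxide of 10 | COc1cc2oc(-c3ccc(OCOC)cc3OCOC)c([Li])c(=O)c2c(O[Li])c1/C=C/C(C)C | intermediate
12 | 2',4'-di-O-MOM-artocarpin | COc1cc2oc(-c3ccc(OCOC)cc3OCOC)c(CC=C(C)C)c(=O)c2c(O)c1/C=C/C(C)C | intermediate
13 | artocarpin | COc1cc2oc(-c3ccc(O)cc3O)c(CC=C(C)C)c(=O)c2c(O)c1/C=C/C(C)C | intermediate
14 | 2-(2,4-dihydroxyphenyl)-3-{[(2S)-3,3-dimethyloxiran-2-yl]methyl}-5-hydroxy-7-methoxy-6-[(E)-3-methylbut-1-en-1-yl]-4H-chromen-4-one | COc1cc2oc(-c3ccc(O)cc3O)c(C[C@@H]3OC3(C)C)c(=O)c2c(O)c1/C=C/C(C)C | intermediate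
15 | CNP0216454.1: oxepino-fused 5,4'-dihydroxy-7-methoxy-6-[(E)-3-methylbut-1-enyl]flavone, C3–CH2–CH(CMe2OH)–O–C2' bridge, (R) at the ring carbon bearing the 2-hydroxypropan-2-yl group | COc1cc2oc3c(c(=O)c2c(O)c1/C=C/C(C)C)C[C@H](C(C)(C)O)Oc1cc(O)ccc1-3 | target

**Step count and risks**
Total steps: 8. Longest linear sequence: 8 (1 → 2 → 4 → 6 → 7 → 10 → 12 → 13 → 15).

Most likely to fail, 1: step 8. The free phenoxides may be oxidised by Oxone/dioxirane, the styrenyl alkene may compete, or the ring may close slowly in the buffer. The fallback sets out from 13 and comes back at 15. Silylation of the two B-ring hydroxyls (TBSCl, imidazole, DMF; the chelated 5-OH is left free) gives 2',4'-bis-O-TBS-artocarpin F1. Shi epoxidation with the same ent-ketone then gives the isolated bis-silyl (S)-epoxide F2. TBAF in THF frees the 2'-phenoxide, which closes the oxepine by the same 7-exo-tet inversion while the 4'-silyl ether is cleaved in the same pot, giving 15.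

Most likely to fail, 2: step 6. The dianion may alkylate poorly (SN2/SN2′ mixtures, O-prenylation, slow reaction of the vinyl anion). The fallback sets out from 10 and comes back at 12, with the coupling polarity reversed. The same lithiation is quenched with I2, a fast and clean trap, to give the 3-iodoflavone F3. Linear-selective Negishi coupling (Pd(OAc)2/CPhos, THF, 25 °C) with prenylzinc bromide F4 (from prenyl bromide, zinc dust and LiCl in THF; one extra equivalent for the free 5-OH) then gives 12.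

Most likely to fail, 3: step 2. The polyanion of unprotected 3 may condense sluggishly with the electron-rich aldehyde. The fallback sets out from 3 and comes back at 6. Mono-benzylation (BnBr, K2CO3, acetone; the second OH stays hydrogen-bonded) gives 1-[2-(benzyloxy)-6-hydroxy-4-methoxyphenyl]ethan-1-one F5. Claisen–Schmidt condensation with 2 gives the 6'-O-benzyl chalcone F6. I2/pyridine as in step 3 gives the 5-O-benzylflavone F7, and hydrogenolysis (H2, Pd/C, EtOAc) returns 6.

**Further compounds**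
F1 | step 8 | 2',4'-bis-O-(tert-butyldimethylsilyl)artocarpin | COc1cc2oc(-c3ccc(O[Si](C)(C)C(C)(C)C)cc3O[Si](C)(C)C(C)(C)C)c(CC=C(C)C)c(=O)c2c(O)c1/C=C/C(C)C
F2 | step 8 | (S)-epoxide of F1 (3-{[(2S)-3,3-dimethyloxiran-2-yl]methyl} compound) | COc1cc2oc(-c3ccc(O[Si](C)(C)C(C)(C)C)cc3O[Si](C)(C)C(C)(C)C)c(C[C@@H]3OC3(C)C)c(=O)c2c(O)c1/C=C/C(C)C
F3 | step 6 | 5-hydroxy-3-iodo-7-methoxy-6-[(E)-3-methylbut-1-en-1-yl]-2-[2,4-bis(methoxymethoxy)phenyl]-4H-chromen-4-one | COc1cc2oc(-c3ccc(OCOC)cc3OCOC)c(I)c(=O)c2c(O)c1/C=C/C(C)C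
F4 | step 6 | prenylzinc bromide | CC(C)=CC[Zn]Br
F5 | step 2 | 1-[2-(benzyloxy)-6-hydroxy-4-methoxyphenyl]ethan-1-one | CC(=O)c1c(O)cc(OC)cc1OCc1ccccc1
F6 | step 2 | (E)-1-[2-(benzyloxy)-6-hydroxy-4-methoxyphenyl]-3-[2,4-bis(methoxymethoxy)phenyl]prop-2-en-1-one | COc1cc(O)c(C(=O)/C=C/c2ccc(OCOC)cc2OCOC)c(OCc2ccccc2)c1
F7 | step 2 | 5-(benzyloxy)-7-methoxy-2-[2,4-bis(methoxymethoxy)phenyl]-4H-chromen-4-one | COc1cc2oc(-c3ccc(OCOC)cc3OCOC)cc(=O)c2c(OCc2ccccc2)c1
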